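(The rate constants are invented, and the outcome is calculated.)

Early in this flask, free catalyst entered the round by binding reagent 200 times faster than it dimerised (forward step alone), so I treated dimerisation as a side loss from the round.

starting material 0.20 mM; reagent 0.220 mM; free catalyst 1.0 µM

    2 free catalyst → spent catalyst (k1 = 17000 M⁻¹ s⁻¹)
    reagent + free catalyst ⇌ catalyst intermediate A (K2 = 1500 M⁻¹, k2 = 31000 M⁻¹ s⁻¹)
    catalyst intermediate B → free catalyst + product (k3 = 4.9 s⁻¹)
    starting material + catalyst intermediate A ⇌ catalyst intermediate B (K4 = 5800 M⁻¹, k4 = 9.2 × 10⁵ M⁻¹ s⁻¹)

1. the form that holds most of the catalyst when 50% of the starting material are converted (catalyst intermediate B / spent catalyst / free catalyst / catalyst intermediate A)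
2. its share of the catalyst then
3. apparent order in free catalyst when 50% of the starting material are converted (percent change of the rate of making product for one percent more free catalyst charged)

I froze the split of the active catalyst at each conversion. Let b be the equilibrium constant of reagent binding times the reagent left, and s the equilibrium constant of starting-material binding times the starting material left. With equilibria, I took free catalyst, catalyst intermediate A and catalyst intermediate B as one to b to bs.

With turnover alone, this flask lost no catalyst. Then I added dimerisation. Dividing its loss by the turnover rate, the logarithm of the active catalyst falls in proportion to conversion, with scale bs(1 + b + bs) times 0.721: the breakdown constant of catalyst intermediate B over two dimerisation constants and the charge of starting material.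

Last I let binding lag. I kept catalyst intermediate B equilibrated with catalyst intermediate A, since it returned faster than it broke down, but the breakdown constant over the constant for catalyst intermediate A returning to free catalyst gave 0.237. So d = 1 + 0.237s divides both intermediates, and the scale becomes (bs/d)(1 + b(1 + s)/d) times 0.721.

| Conversion | b | s | Scale, equilibria | Scale, lagging binding |
|---|---|---|---|---|
| start | 0.330 | 1.16 | 0.472 | 0.337 |
| 25.0% | 0.255 | 0.870 | 0.236 | 0.185 |
| 50% | 0.180 | 0.580 | 0.0966 | 0.0827 |

I call the last column the reach: the fraction of the charged starting material converted while active catalyst falls by a factor of e. Weighting the three rows one, four, one, my reckoned active catalyst left at half conversion came to 8.62% with equilibria and 4.70% with lagging binding. So I committed to spent catalyst at 95.3%. The reach holds no catalyst charge, so in this reckoning the active share at a given conversion does not move with the charge and the rate follows it: order one.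

The forecast gave spent catalyst at 95.6%, order 1, holding that “the active catalyst decays roughly exponentially with conversion”.

The simulation gave spent catalyst at 95.6% and order 1.0, at 18.0 min. One percent more on the forward and back rate constants of reagent binding together raised the rate by 0.71 percent. From then until 150 min, active catalyst in this flask fell from 4.41% to 0.476%, or 2.23 e-folds. The reach there, with the 36.7% of starting material left, was 0.0461. Averaged with 0.0827, it gave 14.4% of the charge as further conversion, and product in this flask stood at 63.3% at 150 min, up from 50%.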